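## Retrosynthetic overview
1. Kazinol B (**1**) comes from its TIPS ether (**2**). The 2-aryl-chroman C2–O bond, which carries the only stereocentre, is formed last by an asymmetric Co–H hydrogen-atom-transfer (MHAT) radical–polar-crossover hydroalkoxylation of the (E)-diarylpropene **3**.
2. **3** is disconnected by Heck coupling into aryl bromide **4** (the B ring, with pyran and prenyl already in place) and 4-allylresorcinol **5** (the A ring).
3. **4** is built from catechol (**6**) by mono-silylation, para-bromination, pyran annulation with prenal, then directed lithiation/Cu-prenylation. **5** is built from resorcinol (**7**) by O-allylation and Claisen rearrangement.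
4. Ring order: pyran ring first, prenyl second, chroman ring last.

Assumptions:
- The Claisen rearrangement of the 3-allyloxyphenol gives mainly the 4-allyl isomer, and the 2-allyl isomer is separable.
- The Heck step gives mainly the (E)-1,3-diarylpropene.
- The Co(salen) enantiomer that gives the (S)-ether is assigned by a test reaction.

## Route

**Step 1**
Reactants: **6** catechol (3 equiv)
Product: **8** 2-(triisopropylsilyloxy)phenol
Conditions: TIPSCl (1.0 equiv), imidazole, CH2Cl2, 0 °C → rt
Reagents that add atoms: TIPSCl, CC(C)[Si](Cl)(C(C)C)C(C)C
Why: Catechol is symmetric, so bulky TIPSCl gives mono-silylation without a regiochemistry problem. TIPS survives LDA at –78 °C and can later be removed with fluoride, avoiding acid that could ionise the benzylic C2–O bond.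

**Step 2**
Reactants: **8**
Product: **9** 4-bromo-2-(triisopropylsilyloxy)phenol
Conditions: NBS (1.0 equiv), CH2Cl2, –40 → 0 °C
Reagents that add atoms: NBS, O=C1CCC(=O)N1Br
Why: Electrophilic aromatic bromination goes para to the free, more strongly donating OH. This puts Br at the carbon that will carry the flavan C2.

**Step 3**
Reactants: **9**; **10** prenal (3-methylbut-2-enal, CC(C)=CC=O)
Product: **11** 6-bromo-2,2-dimethyl-8-(triisopropylsilyloxy)-2H-chromene
Conditions: **10** (3 equiv), EDDA (20 mol%), xylenes, 140 °C
Reagents that add atoms: none
Why: EDDA-catalysed Knoevenagel/6π-oxa-electrocyclisation (a formal [3+3] benzopyran annulation) can only occur at C6, the single free ortho position of the OH.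

**Step 4**
Reactants: **11**; **12** prenyl bromide (CC(C)=CCBr)
Product: **4** 6-bromo-7-(3-methylbut-2-enyl)-8-(triisopropylsilyloxy)-2,2-dimethyl-2H-chromene
Conditions: LDA (1.3 equiv), THF, –78 °C; then CuI (10 mol%), **12** (1.5 equiv), –78 °C → rt
Reagents that add atoms: none
Why: C7–H sits between Br and OTIPS and is the most acidic site. LDA deprotonates it without Br/Li exchange, and Cu-catalysed SN2 alkylation gives the linear prenyl group (directed ortho-metalation/alkylation).

**Step 5**
Reactants: **7** resorcinol (3 equiv); **13** allyl bromide (C=CCBr)
Product: **14** 3-(allyloxy)phenol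
Conditions: K2CO3, acetone, reflux
Reagents that add atoms: none
Why: Williamson mono-O-allylation; excess resorcinol suppresses diallylation.

**Step 6**
Reactants: **14**
Product: **5** 4-allylbenzene-1,3-diol (4-allylresorcinol)
Conditions: PhNEt2, 200 °C (sealed tube)
Reagents that add atoms: none
Why: Aromatic Claisen [3,3] rearrangement goes to the less hindered ortho carbon (C6 of the aryl ether), which is para to the free OH. This gives the allyl arene with the ortho OH needed for chroman closure and the para OH that becomes the 7-OH.

**Step 7**
Reactants: **4**; **5** (1.5 equiv)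
Product: **3** (E)-4-[3-(7-prenyl-8-TIPSO-2,2-dimethyl-2H-chromen-6-yl)prop-2-en-1-yl]benzene-1,3-diol
Conditions: Pd2(dba)3 (2.5 mol%), P(t-Bu)3·HBF4 (10 mol%), Cy2NMe, 1,4-dioxane, 100 °C
Reagents that add atoms: none
Why: Mizoroki–Heck arylation of the terminal allyl alkene, with a bulky electron-rich phosphine to cope with the ortho-substituted bromide. β-H elimination toward the new aryl group gives the conjugated (E)-1,3-diarylpropene.

**Step 8**
Reactants: **3**
Product: **2** TIPS ether of Kazinol B, (S)-configured
Conditions: chiral Co(salen) (3 mol%, the enantiomer that gives the (S)-ether), N-fluoro-2,4,6-trimethylpyridinium BF4 (1.5 equiv), PhSiH3 (1.5 equiv), PhCF3/CH2Cl2, 0 °C → rt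
Reagents that add atoms: none (the silane supplies only H, and the N–F oxidant leaves no atoms)
Why: Proposed new method: Co(III)–H, generated from the Co(salen), oxidant and silane, transfers H• to C3 of the β-alkyl-styrene. This gives the p-alkoxybenzylic C2 radical, which is intercepted by Co to give an alkyl-Co(IV)/benzylic cation species. The ortho phenol OH closes the 6-membered ring, and the chiral salen environment sets the (S) C2 centre in this C–O-forming step (closest known reaction: Shigehisa/Pronin-type asymmetric Co-salen radical–polar-crossover hydroalkoxylation). The para-alkoxystyrene gives the most stabilised radical and should outcompete the hindered prenyl and chromene alkenes. The para OH of the A ring cannot cyclise.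

**Step 9**
Reactants: **2**
Product: **1** Kazinol B
Conditions: TBAF (1.5 equiv), AcOH (1.5 equiv), THF, 0 °C → rt
Reagents that add atoms: none
Why: Fluoride cleaves the aryl silyl ether under buffered, non-acidic conditions, so the benzylic C2 stereocentre is not ionised or racemised and the prenyl, pyran and chroman groups are untouched.

## Compound list
1 | Kazinol B, (S)-flavan | CC(C)=CCc1c([C@@H]2CCc3ccc(O)cc3O2)cc2c(c1O)OC(C)(C)C=C2 | target
2 | TIPS ether of Kazinol B | CC(C)=CCc1c([C@@H]2CCc3ccc(O)cc3O2)cc2C=CC(C)(C)Oc2c1O[Si](C(C)C)(C(C)C)C(C)C | intermediate
3 | (E)-1,3-diarylpropene | Oc1cc(O)ccc1C/C=C/c1cc2C=CC(C)(C)Oc2c(O[Si](C(C)C)(C(C)C)C(C)C)c1CC=C(C)C | intermediate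
4 | 6-bromo-7-prenyl-8-TIPSO-2,2-dimethyl-2H-chromene | CC(C)=CCc1c(Br)cc2C=CC(C)(C)Oc2c1O[Si](C(C)C)(C(C)C)C(C)C | intermediate
5 | 4-allylresorcinol | C=CCc1ccc(O)cc1O | intermediate
6 | catechol | Oc1ccccc1O | starting material
7 | resorcinol | Oc1cccc(O)c1 | starting material
8 | 2-(TIPSO)phenol | CC(C)[Si](C(C)C)(C(C)C)Oc1ccccc1O | intermediate
9 | 4-bromo-2-(TIPSO)phenol | CC(C)[Si](C(C)C)(C(C)C)Oc1cc(Br)ccc1O | intermediate
10 | prenal | CC(C)=CC=O | starting material
11 | 6-bromo-8-TIPSO-2,2-dimethyl-2H-chromene | CC1(C)C=Cc2cc(Br)cc(O[Si](C(C)C)(C(C)C)C(C)C)c2O1 | intermediate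
12 | prenyl bromide | CC(C)=CCBr | starting material
13 | allyl bromide | C=CCBr | starting material
14 | 3-(allyloxy)phenol | C=CCOc1cccc(O)c1 | intermediate

## Totals
Total steps: 9. Longest linear sequence: 7 (steps 1, 2, 3, 4, 7, 8, 9).

## Three steps most likely to fail
1. **Step 8 (asymmetric MHAT hydroalkoxylation).** Risks are competing HAT at the prenyl alkene (possible indane or chroman by-products), N–F oxidation of the free phenols, and ee erosion through the stabilised benzylic cation. Fallback: cyclise a substrate carrying a C7 bromide instead of prenyl, then install prenyl late by Br/Li exchange and CuI-catalysed prenylation. Alternatively, cyclise with achiral Co(salen) and resolve by chiral-phase HPLC.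
2. **Step 4 (lithiation/prenylation between Br and OTIPS).** Risks are aryne formation, halogen dance, retro-Brook silyl migration and SN2′ (reverse-prenyl) products. Fallback: omit the prenyl group at this stage. Take the 8-hydroxychromene, make its 1,1-dimethylpropargyl ether, apply Lindlar reduction, then a thermal Claisen rearrangement, which delivers the C7 prenyl regiospecifically.
3. **Step 7 (Heck on a hindered ortho-substituted bromide).** Risks are low conversion and a mixture of alkene regioisomers. Fallback: Suzuki vinylation of **4** with potassium vinyltrifluoroborate, then Grubbs-II cross-metathesis with **5**, which fixes the (E)-alkene position unambiguously.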